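The numbers in the tables were generated by integration for an exercise.

In a one-step world the charge would fall away exponentially, with product coming fastest at the start. These flasks keep a different ledger, so I book each mole of solid substrate, the limiting reagent, entry by entry.

| flask | solid substrate | temperature | remark | time |
|---|---|---|---|---|
| dusk | 0.065 M | 50 °C | run made earlier |  |
| winter | 0.098 M | 80 °C | run made earlier |  |
| north-east | 0.13 M | 105 °C |  | 8.0 min |
| north-west | 0.13 M | 80 °C |  | 8.0 min |
| south-west | 0.13 M | 55 °C |  | 8.0 min |

| run | time / min | target / % | isomer of the product / % |
|---|---|---|---|
| dusk | 15.0 | 32.4 | 15.4 |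
| dusk | 30.0 | 49.1 | 45.2 |
| dusk | 50.0 | 29.5 | 70.7 |
| dusk | 60.0 | 25.5 | 75.4 |
| dusk | 80.0 | 22.9 | 77.0 |
| dusk | 90.0 | 22.4 | 77.7 |
| winter | 3.00 | 21.7 | 27.5 |
| winter | 6.00 | 37.9 | 60.8 |
| winter | 10.0 | 34.6 | 65.1 |
| winter | 15.0 | 34.9 | 65.8 |
| winter | 20.0 | 35.0 | 64.9 |

(standard deviation of a reading: 0.5 percentage points)

- solid, in amounts per volume of the solution: solid substrate
- the earlier runs were read with a standard deviation of 0.5 percentage points
- at the start none of the solid substrate is in solution
- what has only dissolved of solid substrate counts as not reacted

1. which flask leads in share of target in all that became target or isomer of the product ("all alike" within 1.5 percentage points) (north-east / north-west / south-west / all alike)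
2. share of target in all that became target or isomer of the product, north-east
3. share of target in all that became target or isomer of the product, north-west
4. share of target in all that became target or isomer of the product, south-west

1. Income. In the winter run, target plus isomer of the product read 49.2% after 3.00 min and 98.7% after 6.00 min, twice as much. I read this as a zero-order feed and freeze it: F, booked product per minute, reads 0.0161 M min⁻¹.
2. Closing. I carry the closing time τ, the charge divided by F, the moment the ledger has booked the whole charge as product. For the north-west flask, at the winter temperature, τ is 8.09 min.
3. Transfer. Inside the books, target passes to isomer of the product. The share s is target over target plus isomer. In the winter run, s reads 38.4% at its closing, near 6.00 min, and target then rests near 35.0%.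
4. North-west. Its 8.0 min is about τ, so I take the winter closing share, 38.4%.
5. South-west. The dusk feed reads 0.00207 M min⁻¹, which gives, for the south-west charge at the dusk temperature, τ of 62.8 min, much longer than 8.0 min. The south-west flask is a little hotter than the dusk run, but I expect it to be still early in its ledger, so my estimate is the first dusk share as read, 67.8%.
6. North-east. I expect a resting share above the winter one, and I commit to no number.

The forecast names south-west and gives 45.6% (44% to 47.5%) for north-east, 38.2% (36.8% to 39.8%) for north-west and 68.6% (65% to 72%) for south-west. Its ground: “Target forms first, then relaxes reversibly to isomer”. My own figures differ from its values: 38.4% for north-west and 67.8% for south-west.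

The flasks give 45.2% for north-east, 37.6% for north-west and 70.2% for south-west, so south-west leads.

    target ⇌ isomer of the product (K = 1.90, k = 0.0250 s⁻¹, Ea = 102 kJ mol⁻¹, ΔH = −20.0 kJ mol⁻¹)
    solid substrate ⇌ starting material, rate k2*(cs2 - [starting material]) while solid is left; crystals form when [starting material] > cs2 (solubility = 0.0660 M, k = 0.00430 s⁻¹)
    starting material → target, rate k3*[starting material]/(1 + ([starting material]/sat3)) (0.760 mM, k = 0.530 s⁻¹, Ea = 77.0 kJ mol⁻¹)
    (constants at 80 °C)

The closing time holds on the north-west flask: at 8.0 min, against τ of 8.09 min, its solid substrate stands at 0%. On the north-east flask, the winter F books 49.5% by 4.00 min, and the flask holds 52.2% as target plus isomer of the product. The south-west flask stops with 44.6% still solid, and the short run is the main reason for its share of 70.2%: left ten times as long, that share falls to 23.9%.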